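- Numbering runs outward from the tetronic acid ring: ring carbon C5, exocyclic C6, stereocentre C7, methylenes C8–C10, alkene C11=C12, methylenes C13 and C14, then the 2,4-disubstituted furan and its furan-3-ylmethyl group.
- The retrosynthesis cuts, in order: the enol O–CH3 bond; C5=C6 (aldol addition and dehydration on a methyl tetronate); C7–CH3 together with C6–O (methylalumination and oxidation of a C6=C7 vinyl group); C13–C14 (allyl–furylmethyl coupling); the CH2–furan bond between the two furans (Negishi coupling); and C11–CH3 (cuprate addition to a 2-ynoate).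
- The enabling feature: the only stereocentre, C7, is a methyl-bearing sp3 carbon bonded directly to C6 and followed by the unbranched C8–C10 chain, which is the 2-methylalkyl unit that enantioselective methylmetalation of a terminal C6=C7 alkene delivers. The tetronic acid ring and both furan rings are bought intact, so no ring is formed anywhere.
- Forward: the C6–C13 chain (fragment 1, a Z allylic chloride) and the bis-furan unit carrying C14 (fragment 2) are made separately and joined at C13–C14. The terminal alkene is then carboaluminated and oxidised, and the tetronic acid ring is attached last through C5=C6.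
- Stereochemistry: C7 comes from face selection at C6=C7 by the chiral zirconocene and is not touched afterwards. Z-C11=C12 comes from syn carbocupration of the ynoate. Z-C5=C6 comes from base-mediated elimination that favours the less strained isomer.

Key step: step 11

Assumption: no bond at C7 is made or broken after step 11, so the enantiomeric purity set there is carried to the target; if a minor C7 antipode has to be removed, this is planned for the conjugated ylidene 29 by preparative chromatography on a chiral stationary phase (cellulose tris(3,5-dimethylphenylcarbamate)).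

**Route**

Step 1
Reactants: 1 5-bromopent-1-ene
Product: 2 hept-1-en-6-yne
Conditions: LiC≡CH·H2NCH2CH2NH2, DMSO, 10 °C → rt; pentane extraction, distillation
Reagents that add atoms: lithium acetylide ethylenediamine complex, [Li+].[C-]#C.NCCN
Why: SN2 alkylation of an acetylide anion by an unhindered primary bromide in a dipolar aprotic solvent is a standard terminal-alkyne synthesis and leaves the remote alkene untouched.

Step 2
Reactants: 2 hept-1-en-6-yne
Product: 4 methyl oct-7-en-2-ynoate, via lithium hept-6-en-1-yn-1-ide 3 (not isolated)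
Conditions: n-BuLi, THF, −78 °C; ClCO2Me, −78 → 0 °C
Reagents that add atoms: methyl chloroformate, COC(Cl)=O
Why: Deprotonation of the terminal alkyne and C-acylation of the lithium acetylide by a chloroformate is the routine alkoxycarbonylation route to 2-ynoates.

Step 3
Reactants: 4 methyl oct-7-en-2-ynoate
Product: 6 methyl (2Z)-3-methylocta-2,7-dienoate, via lithium alkenyl(methyl)cuprate 5 (not isolated)
Conditions: Me2CuLi (from CuI and 2 MeLi, THF, 0 °C), THF, −78 °C; MeOH then aq NH4Cl at −78 °C
Reagents that add atoms: lithium dimethylcuprate, [Li+].C[Cu-]C, made from methyllithium, [Li]C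
Why: Conjugate carbocupration of a 2-ynoate is a stereospecific syn addition, so the new methyl and the α-hydrogen end up cis and the pentenyl chain cis to the ester (the Z geometry of C11=C12), provided the alkenylcopper intermediate is protonated at −78 °C before it can equilibrate through the allenoate.

Step 4
Reactants: 6 methyl (2Z)-3-methylocta-2,7-dienoate
Product: 7 (2Z)-3-methylocta-2,7-dien-1-ol
Conditions: i-Bu2AlH (2.3 equiv), CH2Cl2, −78 → 0 °C; aq potassium sodium tartrate (KNaC4H4O6)
Reagents that add atoms: none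
Why: 1,2-Reduction of an α,β-unsaturated ester by i-Bu2AlH gives the allylic alcohol without touching either alkene or the Z geometry.

Step 5
Reactants: 7 (2Z)-3-methylocta-2,7-dien-1-ol
Product: 9 (2Z)-1-chloro-3-methylocta-2,7-diene, via (2Z)-3-methylocta-2,7-dien-1-yl methanesulfonate 8 (not isolated)
Conditions: MsCl, LiCl, 2,4,6-collidine, DMF, 0 °C
Reagents that add atoms: lithium chloride, [Li+].[Cl-]
Why: Mesylation followed by in situ SN2 displacement by chloride under buffered conditions converts primary allylic alcohols into the chlorides without allylic transposition or Z/E scrambling, as in the conversion of nerol into neryl chloride.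

Step 6
Reactants: 10 furan-3-ylmethanol
Product: 12 3-(chloromethyl)furan, via furan-3-ylmethyl methanesulfonate 11 (not isolated)
Conditions: MsCl, LiCl, 2,4,6-collidine, DMF, 0 °C; kept as a cold ethereal solution and used at once
Reagents that add atoms: lithium chloride, [Li+].[Cl-]
Why: The same mesylate-to-chloride SN2 exchange under non-acidic conditions suits the acid-sensitive and volatile furylmethyl system.

Step 7
Reactants: 12 3-(chloromethyl)furan; 13 methyl 5-bromofuran-3-carboxylate
Product: 15 methyl 5-(furan-3-ylmethyl)furan-3-carboxylate, via (furan-3-ylmethyl)zinc chloride 14 (not isolated)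
Conditions: Zn dust, LiCl, THF, rt; then 13, Pd(OAc)2 (2 mol%), SPhos (4 mol%), THF, rt
Reagents that add atoms: none
Why: LiCl-assisted zinc insertion into the benzylic-type C–Cl bond gives an ester-tolerant heteroarylmethylzinc chloride, and Negishi coupling (oxidative addition of zerovalent palladium into the activated C–Br bond next to the furan oxygen, transmetalation, reductive elimination) forms the di(heteroaryl)methane.

Step 8
Reactants: 15 methyl 5-(furan-3-ylmethyl)furan-3-carboxylate
Product: 16 [5-(furan-3-ylmethyl)furan-3-yl]methanol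
Conditions: i-Bu2AlH (2.3 equiv), CH2Cl2, −78 → 0 °C; aq potassium sodium tartrate (KNaC4H4O6)
Reagents that add atoms: none
Why: Hydride reduction of the heteroaryl ester gives the primary alcohol, and the non-acidic work-up spares both furans.

Step 9
Reactants: 16 [5-(furan-3-ylmethyl)furan-3-yl]methanol
Product: 18 4-(chloromethyl)-2-(furan-3-ylmethyl)furan, via [5-(furan-3-ylmethyl)furan-3-yl]methyl methanesulfonate 17 (not isolated)
Conditions: MsCl, LiCl, 2,4,6-collidine, DMF, 0 °C; used directly
Reagents that add atoms: lithium chloride, [Li+].[Cl-]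
Why: Mesylation and chloride displacement (SN2) give the furan-3-ylmethyl-type chloride under buffered conditions that avoid acid-induced oligomerisation of the bis-furylmethane.

Step 10
Reactants: 18 4-(chloromethyl)-2-(furan-3-ylmethyl)furan; 9 (2Z)-1-chloro-3-methylocta-2,7-diene
Product: 20 2-(furan-3-ylmethyl)-4-[(3Z)-4-methylnona-3,8-dien-1-yl]furan, via [5-(furan-3-ylmethyl)furan-3-yl]methylmagnesium chloride 19 (not isolated)
Conditions: Mg turnings, THF, 0 °C → rt (slow addition of 18, high dilution); then 9, Li2CuCl4 (3 mol%), THF, −10 °C → rt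
Reagents that add atoms: none
Why: Copper-catalysed cross-coupling of a furan-3-ylmethyl Grignard reagent with a primary allylic chloride, well established for neryl- and geranyl-type chlorides, forms C13–C14 by direct SN2 attack with retention of the alkene geometry because the γ-carbon C11 is fully substituted.

Step 11
Reactants: 20 2-(furan-3-ylmethyl)-4-[(3Z)-4-methylnona-3,8-dien-1-yl]furan
Product: 22 (2S,6Z)-9-[5-(furan-3-ylmethyl)furan-3-yl]-2,6-dimethylnon-6-en-1-ol, via dimethyl(2-methylalkyl)alane 21 (not isolated)
Conditions: Me3Al (2.5 equiv), (+)-bis(1-neomenthylindenyl)zirconium dichloride (5 mol%), methylaluminoxane (MeAlO)n (promoter), CH2Cl2, 0 °C → rt; then dry O2 (1 atm), 0 °C → rt; aq potassium sodium tartrate (KNaC4H4O6)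
Reagents that add atoms: trimethylaluminium, C[Al](C)C; dioxygen, O=O
Why: Me3Al and methylaluminoxane methylate and ionise the zirconocene dichloride to a chiral cationic methylzirconium species (tetravalent zirconium throughout), which inserts the monosubstituted C6=C7 alkene with zirconium at C6 and the new C7–CH3 bond at the internal carbon; Zr-to-Al transmetalation then releases alane 21 and regenerates the catalyst, and O2 inserts into the C6–Al bond to give the alkoxide that is hydrolysed to 22. The closest known reaction type is the zirconium-catalysed asymmetric methylalumination of unfunctionalised 1-alkenes with in situ oxidation to 2-methylalkan-1-ols. No ring is closed. The configuration at C7 is controlled solely by the catalyst, whose neomenthylindenyl ligands differentiate the two alkene faces, the dextrorotatory complex being the antipode expected to give the (S)-2-methylalkanol. The step needs chemoselectivity for the terminal alkene and enantioface selectivity; the first is secured because the trisubstituted C11=C12 alkene and the aromatic furans do not insert into the hindered Zr–CH3 bond, the second because C8–C10 are unbranched methylenes with no nearby donor group to disturb the catalyst pocket. No later step makes or breaks a bond at C7, so the purity set here is the purity carried to the target.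

Step 12
Reactants: 23 3-methyltetronic acid
Product: 24 4-methoxy-3-methylfuran-2(5H)-one
Conditions: Me2SO4, K2CO3, acetone, reflux
Reagents that add atoms: dimethyl sulfate, COS(=O)(=O)OC
Why: O-Alkylation of the tetronate anion by a hard methylating agent takes place at the C4 oxygen and gives the methyl tetronate, the standard masked form of the acidic enol.

Step 13
Reactants: 22 (2S,6Z)-9-[5-(furan-3-ylmethyl)furan-3-yl]-2,6-dimethylnon-6-en-1-ol
Product: 25 (2S,6Z)-9-[5-(furan-3-ylmethyl)furan-3-yl]-2,6-dimethylnon-6-enal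
Conditions: Dess–Martin periodinane, NaHCO3, CH2Cl2, 0 °C → rt; used at once
Reagents that add atoms: none
Why: Dess–Martin oxidation under bicarbonate buffering is fast and near-neutral, which avoids enolisation of the α-stereogenic aldehyde at C7 and acid damage to the furans.

Step 14
Reactants: 24 4-methoxy-3-methylfuran-2(5H)-one; 25 (2S,6Z)-9-[5-(furan-3-ylmethyl)furan-3-yl]-2,6-dimethylnon-6-enal
Product: 27 5-[(2S,6Z)-9-[5-(furan-3-ylmethyl)furan-3-yl]-1-hydroxy-2,6-dimethylnon-6-en-1-yl]-4-methoxy-3-methylfuran-2(5H)-one (epimer mixture at C5/C6), via lithium 4-methoxy-3-methylfuran-2-olate 26 (not isolated)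
Conditions: LiN(i-Pr)2, THF, −78 °C; then 25, −78 °C; aq NH4Cl
Reagents that add atoms: none
Why: Deprotonation of the methyl tetronate at C5 gives an aromatic furan-2-olate that adds to aldehydes through C5 (vinylogous aldol addition of a lithiated tetronate); at −78 °C addition outruns enolisation of the aldehyde so C7 is retained, and the two new centres at C5 and C6 are formed unselectively and removed in the next step.

Step 15
Reactants: 27 5-[(2S,6Z)-9-[5-(furan-3-ylmethyl)furan-3-yl]-1-hydroxy-2,6-dimethylnon-6-en-1-yl]-4-methoxy-3-methylfuran-2(5H)-one (epimer mixture)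
Product: 29 (5Z)-5-[(2S,6Z)-9-[5-(furan-3-ylmethyl)furan-3-yl]-2,6-dimethylnon-6-en-1-ylidene]-4-methoxy-3-methylfuran-2(5H)-one, via C6 methanesulfonate 28 (not isolated)
Conditions: MsCl, Et3N, CH2Cl2, 0 °C; then DBU, 0 °C → rt; chromatography (on a chiral stationary phase if required)
Reagents that add atoms: none
Why: Mesylation and base-induced E1cB elimination through the C5 furanolate create the exocyclic C5=C6 alkene, and the Z isomer (chain syn to the ring oxygen) is expected to prevail because the E isomer forces the chain against the C4 methoxy group, while the C7 hydrogen is too weakly acidic to be removed by DBU.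

Step 16
Reactants: 29 (5Z)-5-[(2S,6Z)-9-[5-(furan-3-ylmethyl)furan-3-yl]-2,6-dimethylnon-6-en-1-ylidene]-4-methoxy-3-methylfuran-2(5H)-one
Product: 31 (5Z)-5-[(2S,6Z)-9-[5-(furan-3-ylmethyl)furan-3-yl]-2,6-dimethylnon-6-en-1-ylidene]-4-hydroxy-3-methylfuran-2(5H)-one (CNP0237196.4), via lithium tetronate 30 (not isolated)
Conditions: LiCl (excess), DMF, 100 °C, Ar, dark; then cold 0.5 M HCl to pH 2–3, rapid extraction
Reagents that add atoms: none
Why: Nucleophilic SN2 O-demethylation, in which chloride attacks the methyl group of the vinylogous methyl carbonate and the delocalised tetronate leaves, followed by acidification, frees the tetronic acid without touching C7 or either alkene.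

**Compound list**

1 | 5-bromopent-1-ene | C=CCCCBr | starting material
2 | hept-1-en-6-yne | C=CCCCC#C | intermediate
3 | lithium hept-6-en-1-yn-1-ide | [Li]C#CCCCC=C | intermediate (not isolated)
4 | methyl oct-7-en-2-ynoate | C=CCCCC#CC(=O)OC | intermediate
5 | lithium [(2E)-1-methoxy-3-methyl-1-oxoocta-2,7-dien-2-yl](methyl)cuprate | C=CCCC/C(C)=C(/[Cu-]C)C(=O)OC.[Li+] | intermediate (not isolated)
6 | methyl (2Z)-3-methylocta-2,7-dienoate | C=CCCC/C(C)=C\C(=O)OC | intermediate
7 | (2Z)-3-methylocta-2,7-dien-1-ol | C=CCCC/C(C)=C\CO | intermediate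
8 | (2Z)-3-methylocta-2,7-dien-1-yl methanesulfonate | C=CCCC/C(C)=C\COS(C)(=O)=O | intermediate (not isolated)
9 | (2Z)-1-chloro-3-methylocta-2,7-diene | C=CCCC/C(C)=C\CCl | intermediate
10 | furan-3-ylmethanol | OCc1ccoc1 | starting material
11 | furan-3-ylmethyl methanesulfonate | CS(=O)(=O)OCc1ccoc1 | intermediate (not isolated)
12 | 3-(chloromethyl)furan | ClCc1ccoc1 | intermediate
13 | methyl 5-bromofuran-3-carboxylate | COC(=O)c1coc(Br)c1 | starting material
14 | (furan-3-ylmethyl)zinc chloride | Cl[Zn]Cc1ccoc1 | intermediate (not isolated)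
15 | methyl 5-(furan-3-ylmethyl)furan-3-carboxylate | COC(=O)c1coc(Cc2ccoc2)c1 | intermediate
16 | [5-(furan-3-ylmethyl)furan-3-yl]methanol | OCc1coc(Cc2ccoc2)c1 | intermediate
17 | [5-(furan-3-ylmethyl)furan-3-yl]methyl methanesulfonate | CS(=O)(=O)OCc1coc(Cc2ccoc2)c1 | intermediate (not isolated)
18 | 4-(chloromethyl)-2-(furan-3-ylmethyl)furan | ClCc1coc(Cc2ccoc2)c1 | intermediate
19 | [5-(furan-3-ylmethyl)furan-3-yl]methylmagnesium chloride | Cl[Mg]Cc1coc(Cc2ccoc2)c1 | intermediate (not isolated)
20 | 2-(furan-3-ylmethyl)-4-[(3Z)-4-methylnona-3,8-dien-1-yl]furan | C=CCCC/C(C)=C\CCc1coc(Cc2ccoc2)c1 | intermediate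
21 | dimethyl[(2S,6Z)-9-[5-(furan-3-ylmethyl)furan-3-yl]-2,6-dimethylnon-6-en-1-yl]alane | C[Al](C)C[C@@H](C)CCC/C(C)=C\CCc1coc(Cc2ccoc2)c1 | intermediate (not isolated)
22 | (2S,6Z)-9-[5-(furan-3-ylmethyl)furan-3-yl]-2,6-dimethylnon-6-en-1-ol | OC[C@@H](C)CCC/C(C)=C\CCc1coc(Cc2ccoc2)c1 | intermediate
23 | 3-methyltetronic acid (4-hydroxy-3-methylfuran-2(5H)-one) | CC1=C(O)COC1=O | starting material
24 | 4-methoxy-3-methylfuran-2(5H)-one | COC1=C(C)C(=O)OC1 | intermediate
25 | (2S,6Z)-9-[5-(furan-3-ylmethyl)furan-3-yl]-2,6-dimethylnon-6-enal | O=C[C@@H](C)CCC/C(C)=C\CCc1coc(Cc2ccoc2)c1 | intermediate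
26 | lithium 4-methoxy-3-methylfuran-2-olate | COc1coc([O-])c1C.[Li+] | intermediate (not isolated)
27 | 5-[(2S,6Z)-9-[5-(furan-3-ylmethyl)furan-3-yl]-1-hydroxy-2,6-dimethylnon-6-en-1-yl]-4-methoxy-3-methylfuran-2(5H)-one (epimer mixture at C5 and C6) | COC1=C(C)C(=O)OC1C(O)[C@@H](C)CCC/C(C)=C\CCc1coc(Cc2ccoc2)c1 | intermediate
28 | (2S,6Z)-9-[5-(furan-3-ylmethyl)furan-3-yl]-1-(3-methoxy-4-methyl-5-oxo-2,5-dihydrofuran-2-yl)-2,6-dimethylnon-6-en-1-yl methanesulfonate (epimer mixture) | COC1=C(C)C(=O)OC1C(OS(C)(=O)=O)[C@@H](C)CCC/C(C)=C\CCc1coc(Cc2ccoc2)c1 | intermediate (not isolated)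
29 | (5Z)-5-[(2S,6Z)-9-[5-(furan-3-ylmethyl)furan-3-yl]-2,6-dimethylnon-6-en-1-ylidene]-4-methoxy-3-methylfuran-2(5H)-one | CC1=C(OC)/C(=C/[C@@H](C)CCC/C(C)=C\CCc2coc(Cc3ccoc3)c2)OC1=O | intermediate
30 | lithium (5Z)-5-[(2S,6Z)-9-[5-(furan-3-ylmethyl)furan-3-yl]-2,6-dimethylnon-6-en-1-ylidene]-3-methyl-2-oxo-2,5-dihydrofuran-4-olate | CC1=C([O-])/C(=C/[C@@H](C)CCC/C(C)=C\CCc2coc(Cc3ccoc3)c2)OC1=O.[Li+] | intermediate (not isolated)
31 | (5Z)-5-[(2S,6Z)-9-[5-(furan-3-ylmethyl)furan-3-yl]-2,6-dimethylnon-6-en-1-ylidene]-4-hydroxy-3-methylfuran-2(5H)-one | CC1=C(O)/C(=C/[C@@H](C)CCC/C(C)=C\CCc2coc(Cc3ccoc3)c2)OC1=O | target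

**Step count and risks**

Total step count: 16. Longest linear sequence: 11 steps (steps 1–5, 10, 11 and 13–16, from 5-bromopent-1-ene). The bis-furan branch (steps 6–9) and the tetronate methylation (step 12) are side branches.

Steps most likely to fail:

1. Step 11. The chiral zirconocene may discriminate the two faces of C6=C7 too weakly to deliver material of useful enantiomeric purity, a shortfall that no later bond-forming step corrects. Alternatively, the Lewis-acidic aluminium and cationic zirconium medium, or the oxygen quench, may degrade the bis-furylmethane before insertion is complete. The fallback replaces catalytic carbometalation by auxiliary-controlled α-methylation; it sets out from 20 and rejoins the route at 25. Hydroboration of the terminal alkene of 20 with 9-BBN in THF would give 9-[(6Z)-9-[5-(furan-3-ylmethyl)furan-3-yl]-6-methylnon-6-en-1-yl]-9-borabicyclo[3.3.1]nonane F1, which NaBO3·4H2O would oxidise to (6Z)-9-[5-(furan-3-ylmethyl)furan-3-yl]-6-methylnon-6-en-1-ol F2. Buffered Dess–Martin oxidation would give (6Z)-9-[5-(furan-3-ylmethyl)furan-3-yl]-6-methylnon-6-enal F3. Condensation with (R)-1-amino-2-(methoxymethyl)pyrrolidine would give the RAMP hydrazone (1E,6Z)-9-[5-(furan-3-ylmethyl)furan-3-yl]-N-[(2R)-2-(methoxymethyl)pyrrolidin-1-yl]-6-methylnon-6-en-1-imine F4. LiN(i-Pr)2 in THF would generate the lithium azaenolate of the RAMP hydrazone F5, and methylation with MeI at −100 °C would set C7 in (1E,2S,6Z)-9-[5-(furan-3-ylmethyl)furan-3-yl]-N-[(2R)-2-(methoxymethyl)pyrrolidin-1-yl]-2,6-dimethylnon-6-en-1-imine F6. The R auxiliary is chosen because the incoming methyl is the lower-ranking substituent. Two-phase cleavage with saturated aqueous oxalic acid and Et2O would release aldehyde 25; steps 14 to 16 then follow unchanged, and step 13 is not needed.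

2. Step 10. Magnesium insertion into the furylmethyl chloride may be accompanied by Wurtz-type homocoupling. The ambident furylmethyl nucleophile may react through a ring carbon, and the allylic partner may suffer SN2′ attack or partial Z-to-E isomerisation. The fallback replaces the Grignard coupling by sulfone alkylation and reductive desulfonylation; it sets out from 18 and 9 and rejoins the route at 20. Displacement of chloride from 18 with PhSO2Na in DMF would give 2-(furan-3-ylmethyl)-4-[(phenylsulfonyl)methyl]furan F7. Deprotonation with n-BuLi in THF at −78 °C would give lithio[5-(furan-3-ylmethyl)furan-3-yl](phenylsulfonyl)methane F8. Alkylation of this soft carbanion by allylic chloride 9 in a plain SN2 reaction would give 2-(furan-3-ylmethyl)-4-[(3Z)-4-methyl-1-(phenylsulfonyl)nona-3,8-dien-1-yl]furan F9 (racemic at the sulfonyl carbon). Reductive desulfonylation of this non-allylic sulfone with Na(Hg) and Na2HPO4 in MeOH–THF at −20 °C would then give 20 without alkene migration.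

3. Step 16. Dealkylation by chloride may be too slow below the temperature at which the C5=C6 ylidene isomerises or the furan-rich polyene decomposes. The fallback changes the enol protecting group to one removed by a different mechanism; it sets out from 23 and 25 and rejoins the route at 31. Mitsunobu O-allylation of 23 (allyl alcohol, PPh3, diisopropyl azodicarboxylate, THF) would give 3-methyl-4-(prop-2-en-1-yloxy)furan-2(5H)-one F10. LiN(i-Pr)2 at −78 °C would convert it into lithium 3-methyl-4-(prop-2-en-1-yloxy)furan-2-olate F11, which would add to 25 to give 5-[(2S,6Z)-9-[5-(furan-3-ylmethyl)furan-3-yl]-1-hydroxy-2,6-dimethylnon-6-en-1-yl]-3-methyl-4-(prop-2-en-1-yloxy)furan-2(5H)-one F12. Mesylation would give the corresponding C6 methanesulfonate F13, and DBU elimination would give (5Z)-5-[(2S,6Z)-9-[5-(furan-3-ylmethyl)furan-3-yl]-2,6-dimethylnon-6-en-1-ylidene]-3-methyl-4-(prop-2-en-1-yloxy)furan-2(5H)-one F14. Zerovalent palladium (Pd(PPh3)4, catalytic) with morpholine as allyl acceptor in THF at rt would then remove the allyl group under neutral conditions and give 31 after a cold dilute-acid wash.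

**Further compounds**

F1 | step 11 | 9-[(6Z)-9-[5-(furan-3-ylmethyl)furan-3-yl]-6-methylnon-6-en-1-yl]-9-borabicyclo[3.3.1]nonane | C12CCCC(CCC1)B2CCCCC/C(C)=C\CCc1coc(Cc2ccoc2)c1
F2 | step 11 | (6Z)-9-[5-(furan-3-ylmethyl)furan-3-yl]-6-methylnon-6-en-1-ol | OCCCCC/C(C)=C\CCc1coc(Cc2ccoc2)c1
F3 | step 11 | (6Z)-9-[5-(furan-3-ylmethyl)furan-3-yl]-6-methylnon-6-enal | O=CCCCC/C(C)=C\CCc1coc(Cc2ccoc2)c1
F4 | step 11 | (1E,6Z)-9-[5-(furan-3-ylmethyl)furan-3-yl]-N-[(2R)-2-(methoxymethyl)pyrrolidin-1-yl]-6-methylnon-6-en-1-imine | COC[C@H]1CCCN1/N=C/CCCC/C(C)=C\CCc1coc(Cc2ccoc2)c1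
F5 | step 11 | lithium azaenolate of the RAMP hydrazone | COC[C@H]1CCCN1[N-]/C=C/CCC/C(C)=C\CCc1coc(Cc2ccoc2)c1.[Li+]
F6 | step 11 | (1E,2S,6Z)-9-[5-(furan-3-ylmethyl)furan-3-yl]-N-[(2R)-2-(methoxymethyl)pyrrolidin-1-yl]-2,6-dimethylnon-6-en-1-imine | COC[C@H]1CCCN1/N=C/[C@@H](C)CCC/C(C)=C\CCc1coc(Cc2ccoc2)c1
F7 | step 10 | 2-(furan-3-ylmethyl)-4-[(phenylsulfonyl)methyl]furan | O=S(=O)(Cc1coc(Cc2ccoc2)c1)c1ccccc1
F8 | step 10 | lithio[5-(furan-3-ylmethyl)furan-3-yl](phenylsulfonyl)methane | [Li]C(c1coc(Cc2ccoc2)c1)S(=O)(=O)c1ccccc1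
F9 | step 10 | 2-(furan-3-ylmethyl)-4-[(3Z)-4-methyl-1-(phenylsulfonyl)nona-3,8-dien-1-yl]furan (racemic) | C=CCCC/C(C)=C\CC(c1coc(Cc2ccoc2)c1)S(=O)(=O)c1ccccc1
F10 | step 16 | 3-methyl-4-(prop-2-en-1-yloxy)furan-2(5H)-one | C=CCOC1=C(C)C(=O)OC1
F11 | step 16 | lithium 3-methyl-4-(prop-2-en-1-yloxy)furan-2-olate | C=CCOc1coc([O-])c1C.[Li+]
F12 | step 16 | 5-[(2S,6Z)-9-[5-(furan-3-ylmethyl)furan-3-yl]-1-hydroxy-2,6-dimethylnon-6-en-1-yl]-3-methyl-4-(prop-2-en-1-yloxy)furan-2(5H)-one (epimer mixture) | C=CCOC1=C(C)C(=O)OC1C(O)[C@@H](C)CCC/C(C)=C\CCc1coc(Cc2ccoc2)c1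
F13 | step 16 | C6 methanesulfonate of the allyl tetronate aldol adduct (epimer mixture) | C=CCOC1=C(C)C(=O)OC1C(OS(C)(=O)=O)[C@@H](C)CCC/C(C)=C\CCc1coc(Cc2ccoc2)c1
F14 | step 16 | (5Z)-5-[(2S,6Z)-9-[5-(furan-3-ylmethyl)furan-3-yl]-2,6-dimethylnon-6-en-1-ylidene]-3-methyl-4-(prop-2-en-1-yloxy)furan-2(5H)-one | CC1=C(OCC=C)/C(=C/[C@@H](C)CCC/C(C)=C\CCc2coc(Cc3ccoc3)c2)OC1=O
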